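**Retrosynthetic overview**
1. Target 10 ⇐ cis-diacetate 9 ⇐ allylic diazene 8: a retro-ene loss of N2 carries hydrogen from nitrogen on C4 to C2 and places the double bond at C3=C4.
2. Diazene 8 ⇐ hydrazide adduct 6 ⇐ symmetric diene 5 by one catalytic 1,4-hydrazidoarylation: the C4–N bond forms first (enantio-determining), then the C1–C8a bond.
3. Diene 5 ⇐ twofold Heck reaction of 2,3-dimethylbutadiene 2 with bromosyringol 1, used as its acetate 3.
4. Ring order: both benzene rings are bought; the dihydronaphthalene carbocycle is the only ring built (step 2). Nitrogen only relays stereochemistry and leaves as N2.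

Assumption: the sense of induction of the new palladium catalyst cannot be known in advance, so the ligand antipode that gives 6 as drawn is taken; locants for 6–10 follow the target (C1 carries the pendant aryl ring, ring A is the fused benzene ring).

**Step 1**
Reactants: 1 4-bromo-2,6-dimethoxyphenol; 2 2,3-dimethylbuta-1,3-diene
Product: 5 (1E,3E)-1,4-bis(4-acetoxy-3,5-dimethoxyphenyl)-2,3-dimethylbuta-1,3-diene, via aryl acetate 3 (not isolated), via monoaryl diene 4 (not isolated)
Conditions: Ac2O (1.1 equiv), Et3N, DMAP (cat.), DMF, 23 °C; then 2 (0.45 equiv), Pd(OAc)2 (5 mol %), P(o-tol)3 (12 mol %), Et3N, 110 °C, sealed tube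
Reagents that add atoms: acetic anhydride, CC(=O)OC(C)=O
Why: O-acetylation followed by a twofold Mizoroki–Heck reaction, in which arylpalladium adds to each free diene terminus and β-hydride elimination from the π-allyl intermediate returns the conjugated E-alkene; the acetate keeps the phenol from interfering here and from forming quinone methides later.

**Step 2**
Reactants: 5 (1E,3E)-1,4-bis(4-acetoxy-3,5-dimethoxyphenyl)-2,3-dimethylbuta-1,3-diene
Product: 6 4-[(1R,4R)-7-acetoxy-6,8-dimethoxy-2,3-dimethyl-4-{1-[(2-nitrophenyl)sulfonyl]-2-(propan-2-ylidene)hydrazinyl}-1,4-dihydronaphthalen-1-yl]-2,6-dimethoxyphenyl acetate (aryl at C1 and nitrogen at C4 trans)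
Conditions: Pd(MeCN)4(BF4)2 (10 mol %), tBu-PyOx [4-tert-butyl-2-(pyridin-2-yl)-4,5-dihydrooxazole] (12 mol %, as the single enantiomer that gives 6), IPNBSH (1.2 equiv), 2,6-dimethyl-1,4-benzoquinone (1.2 equiv), K2HPO4 (20 mol %), THF, 0 → 23 °C
Reagents that add atoms: N'-isopropylidene-2-nitrobenzenesulfonohydrazide (IPNBSH), CC(C)=NNS(=O)(=O)c1ccccc1[N+](=O)[O-]
Why: Proposed new method: enantioselective 1,4-hydrazidoarylation of a 1,3-diene by divalent palladium — the chiral PyOx–palladium cation binds the s-cis diene, the IPNBSH nitrogen attacks one benzylic terminus on the face opposite palladium (enantio-determining C–N bond formation that sets C4; the two termini are equivalent by symmetry), the resulting π-allylpalladium is then attacked at its far terminus, again opposite palladium, by the ortho carbon of the aryl ring on the new C–N carbon (six-membered ring closure, sets C1 trans to nitrogen), and the quinone reoxidises zerovalent palladium; the closest known reactions are the Bäckvall palladium/benzoquinone 1,4-difunctionalisation of 1,3-dienes, enantioselective aza-Wacker aminopalladation and the Movassaghi allylic substitution with IPNBSH.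

**Step 3**
Reactants: 6 the hydrazide adduct of step 2
Product: 10 (1S,2S)-1-(4-hydroxy-3,5-dimethoxyphenyl)-6,8-dimethoxy-2,3-dimethyl-1,2-dihydronaphthalen-7-ol, via N-aminosulfonamide 7 (not isolated), via allylic diazene 8 (not isolated), via cis-diacetate 9 (not isolated)
Conditions: CF3CH2OH–H2O (1:1), 23 °C, 3 h; then NH3 (7 M in MeOH), 0 → 23 °C, under Ar
Reagents that add atoms: none
Why: Myers–Movassaghi allylic diazene rearrangement: hydrazone hydrolysis and loss of sulfinate give the monoalkyl diazene, whose concerted retro-ene loss of N2 moves hydrogen suprafacially from nitrogen at C4 to C2 on the face opposite the C1 aryl group (so methyl ends cis to aryl) and shifts the double bond to C3=C4 without acid; ammonolysis then frees both phenols.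

**Compound list**
1 | 4-bromo-2,6-dimethoxyphenol | COc1cc(Br)cc(OC)c1O | starting material
2 | 2,3-dimethylbuta-1,3-diene | CC(=C)C(C)=C | starting material
3 | 4-bromo-2,6-dimethoxyphenyl acetate | COc1cc(Br)cc(OC)c1OC(C)=O | intermediate
4 | 4-[(1E)-2,3-dimethylbuta-1,3-dien-1-yl]-2,6-dimethoxyphenyl acetate | COc1cc(/C=C(C)/C(C)=C)cc(OC)c1OC(C)=O | intermediate
5 | (1E,3E)-1,4-bis(4-acetoxy-3,5-dimethoxyphenyl)-2,3-dimethylbuta-1,3-diene | COc1cc(/C=C(C)/C(C)=C/c2cc(OC)c(OC(C)=O)c(OC)c2)cc(OC)c1OC(C)=O | intermediate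
6 | 4-[(1R,4R)-7-acetoxy-6,8-dimethoxy-2,3-dimethyl-4-{1-[(2-nitrophenyl)sulfonyl]-2-(propan-2-ylidene)hydrazinyl}-1,4-dihydronaphthalen-1-yl]-2,6-dimethoxyphenyl acetate (trans) | COc1cc(cc(OC)c1OC(C)=O)[C@@H]2C(C)=C(C)[C@@H](N(N=C(C)C)S(=O)(=O)c4ccccc4[N+](=O)[O-])c3cc(OC)c(OC(C)=O)c(OC)c32 | intermediate
7 | 4-[(1R,4R)-7-acetoxy-6,8-dimethoxy-2,3-dimethyl-4-{1-[(2-nitrophenyl)sulfonyl]hydrazinyl}-1,4-dihydronaphthalen-1-yl]-2,6-dimethoxyphenyl acetate | COc1cc(cc(OC)c1OC(C)=O)[C@@H]2C(C)=C(C)[C@@H](N(N)S(=O)(=O)c4ccccc4[N+](=O)[O-])c3cc(OC)c(OC(C)=O)c(OC)c32 | intermediate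
8 | 4-[(1R,4R)-7-acetoxy-4-diazenyl-6,8-dimethoxy-2,3-dimethyl-1,4-dihydronaphthalen-1-yl]-2,6-dimethoxyphenyl acetate | COc1cc(cc(OC)c1OC(C)=O)[C@@H]2C(C)=C(C)[C@@H](N=N)c3cc(OC)c(OC(C)=O)c(OC)c32 | intermediate
9 | 4-[(1S,2S)-7-acetoxy-6,8-dimethoxy-2,3-dimethyl-1,2-dihydronaphthalen-1-yl]-2,6-dimethoxyphenyl acetate (cis) | COc1cc([C@H]2c3c(cc(OC)c(OC(C)=O)c3OC)C=C(C)[C@H]2C)cc(OC)c1OC(C)=O | intermediate
10 | (1S,2S)-1-(4-hydroxy-3,5-dimethoxyphenyl)-6,8-dimethoxy-2,3-dimethyl-1,2-dihydronaphthalen-7-ol (cis; CNP0141907.1) | COc1cc([C@H]2c3c(cc(OC)c(O)c3OC)C=C(C)[C@H]2C)cc(OC)c1O | target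

**Total step count:** 3. **Longest linear sequence:** 3.

**Steps most likely to fail**

Step 2 (the proposed new reaction). The risks are a second nitrogen attack on the π-allyl intermediate, β-hydride loss, weak binding of the hindered diene to palladium, and unknown enantioselectivity. The fallback uses known reaction types, sets out from 5 and rejoins at 8. Diene 5 undergoes a thermal azo Diels–Alder reaction with bis(2,2,2-trichloroethyl) azodicarboxylate (toluene, 23 °C) to give the cis (meso) tetrahydropyridazine F1, in which the Z-alkene is locked in the ring. BF3·OEt2 (CH2Cl2, −40 °C) ionises one benzylic-allylic C–N bond, and the aryl ring on the other nitrogen-bearing carbon closes by intramolecular Friedel–Crafts alkylation. The bulky hydrazide is expected to sit pseudoaxial, away from the C3 methyl, so ring closure on the opposite face should give the trans-4-hydrazido-1-aryl-1,4-dihydronaphthalene. This forms as a racemate of the (1R,4R) bis-carbamate F2 and its mirror image F3, which are separated by preparative HPLC on a chiral stationary phase. Zn/AcOH in THF removes both trichloroethyl carbamates from F2 to give the allylic hydrazine F4, and air oxidation gives diazene 8, which continues as in step 3.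

Step 3. The risk is ionisation of the benzylic-allylic C–N bond in the ionising solvent, which would lead to the aromatic arylnaphthalene instead of the diazene. The fallback sets out from 6 and rejoins at 10. Thiophenol and K2CO3 in MeOH–DMF remove the 2-nitrobenzenesulfonyl group by the Fukuyama thiolate cleavage and at the same time methanolyse both aryl acetates, giving the N-alkyl acetone hydrazone bisphenol F5. Mild aqueous AcOH in THF hydrolyses the hydrazone to the monoalkylhydrazine F6. Air oxidises F6 to the phenolic allylic diazene F7, which undergoes the same retro-ene loss of N2 to give 10 directly.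

Step 1. The risks are mono-arylation, the cross-conjugated isomer from β-hydride loss at a methyl group, and E/Z mixtures. The fallback sets out from aryl acetate 3 (made from 1 as in step 1) and rejoins at 5. Sonogashira coupling of 3 with propyne (Pd(PPh3)2Cl2, CuI, Et3N) gives the arylpropyne F8. Cp2Zr(py)(Me3SiC≡CSiMe3) in THF couples two molecules of F8 reductively to the zirconacyclopentadiene F9, with the aryl groups next to zirconium. Protonolysis with aqueous HCl replaces both C–Zr bonds by C–H with retention and gives the (1E,3E)-diene 5.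

**Further compounds**
F1 | step 2 | bis(2,2,2-trichloroethyl) cis-3,6-bis(4-acetoxy-3,5-dimethoxyphenyl)-4,5-dimethyl-3,6-dihydropyridazine-1,2-dicarboxylate (meso) | CC1=C(C)[C@H](c2cc(OC)c(OC(C)=O)c(OC)c2)N(C(=O)OCC(Cl)(Cl)Cl)N(C(=O)OCC(Cl)(Cl)Cl)[C@@H]1c1cc(OC)c(OC(C)=O)c(OC)c1
F2 | step 2 | bis(2,2,2-trichloroethyl) 1-[(1R,4R)-6-acetoxy-4-(4-acetoxy-3,5-dimethoxyphenyl)-5,7-dimethoxy-2,3-dimethyl-1,4-dihydronaphthalen-1-yl]hydrazine-1,2-dicarboxylate (trans) | COc1cc(cc(OC)c1OC(C)=O)[C@@H]2C(C)=C(C)[C@@H](N(NC(=O)OCC(Cl)(Cl)Cl)C(=O)OCC(Cl)(Cl)Cl)c3cc(OC)c(OC(C)=O)c(OC)c32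
F3 | step 2 | (1S,4S) enantiomer of F2 | COc1cc(cc(OC)c1OC(C)=O)[C@H]2C(C)=C(C)[C@H](N(NC(=O)OCC(Cl)(Cl)Cl)C(=O)OCC(Cl)(Cl)Cl)c3cc(OC)c(OC(C)=O)c(OC)c32
F4 | step 2 | 4-[(1R,4R)-7-acetoxy-4-hydrazinyl-6,8-dimethoxy-2,3-dimethyl-1,4-dihydronaphthalen-1-yl]-2,6-dimethoxyphenyl acetate | COc1cc(cc(OC)c1OC(C)=O)[C@@H]2C(C)=C(C)[C@@H](NN)c3cc(OC)c(OC(C)=O)c(OC)c32
F5 | step 3 | 4-[(1R,4R)-7-hydroxy-6,8-dimethoxy-2,3-dimethyl-4-[2-(propan-2-ylidene)hydrazinyl]-1,4-dihydronaphthalen-1-yl]-2,6-dimethoxyphenol | COc1cc(cc(OC)c1O)[C@@H]2C(C)=C(C)[C@@H](NN=C(C)C)c3cc(OC)c(O)c(OC)c32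
F6 | step 3 | 4-[(1R,4R)-4-hydrazinyl-7-hydroxy-6,8-dimethoxy-2,3-dimethyl-1,4-dihydronaphthalen-1-yl]-2,6-dimethoxyphenol | COc1cc(cc(OC)c1O)[C@@H]2C(C)=C(C)[C@@H](NN)c3cc(OC)c(O)c(OC)c32
F7 | step 3 | 4-[(1R,4R)-4-diazenyl-7-hydroxy-6,8-dimethoxy-2,3-dimethyl-1,4-dihydronaphthalen-1-yl]-2,6-dimethoxyphenol | COc1cc(cc(OC)c1O)[C@@H]2C(C)=C(C)[C@@H](N=N)c3cc(OC)c(O)c(OC)c32
F8 | step 1 | 2,6-dimethoxy-4-(prop-1-yn-1-yl)phenyl acetate | CC#Cc1cc(OC)c(OC(C)=O)c(OC)c1
F9 | step 1 | 1,1-bis(cyclopentadienyl)-2,5-bis(4-acetoxy-3,5-dimethoxyphenyl)-3,4-dimethylzirconacyclopenta-2,4-diene | CC1=C(c2cc(OC)c(OC(C)=O)c(OC)c2)[Zr](C2C=CC=C2)(C2C=CC=C2)C(c2cc(OC)c(OC(C)=O)c(OC)c2)=C1C
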